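## Analysis of the target

Compound 19 is a macrocyclic bis(bibenzyl): four benzene rings joined by two CH2CH2 bridges and two diaryl ether oxygens into one 17-membered ring. Ring A is a 5-alkylbenzene-1,2,3-triol whose terminal O3 is the ether oxygen to ring B. Ring B is a para-phenylene linked through CH2CH2 to C1 of ring C. Ring C carries the second ether oxygen at C2 and a catechol at C3 and C4; that oxygen leads to the ortho-phenylene ring D, whose neighbouring carbon returns through CH2CH2 to C5 of ring A. There is no stereocentre and no stereo element in the structure, so stereocontrol is not needed. The sensitive groups are the two catechol units, which oxidise easily to quinones in air and base, so the free phenols should appear only in the last step. The hard points are telling six phenolic oxygens apart, closing the large ring, and forming the ring C ether at C2, which is flanked by the chain at C1 and the oxygen at C3. The strategy rests on this last feature: the C3 hydroxyl is carried as a formyl group, which activates a fluorine at C2 for displacement by the ring D phenoxide and is afterwards exchanged for oxygen.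

## Retrosynthetic reasoning

19 to 18. The three O–CH3 bonds (ring C O4 and the two free oxygens of ring A) are cut last. Methyl ethers survive every earlier step, and a Lewis-acid demethylation at the end releases the air-sensitive catechols only once.

18 to 16. The C3–O bond of ring C is traced back to a C3–CHO bond. A Dakin-type oxidation replaces the formyl carbon by oxygen through aryl migration, via formate 17. The formyl group is therefore a masked hydroxyl and no atom has to be carried only as an activator.

16 to 15 (key disconnection). The bond between C2 of ring C and the ring D oxygen is cut, which opens the macrocycle to the fluoro aldehyde phenol 15. This is the most hindered bond of the target and the hardest to make by a copper-mediated coupling. Made by addition–elimination at a C–F carbon with an ortho formyl group, it needs only a carbonate base, and the ring closes in the same step. The other ring bonds (the unhindered ring A–O–ring B ether and the two ethylene bridges) are easy to form intermolecularly and are better made earlier.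

15 to 14. The ring D phenol is kept as a methoxymethyl ether until just before cyclisation, so that it is distinguished from the ring A phenol during the first ether formation and is absent as a nucleophile during the palladium coupling.

14 to 9 and 12. The sp3–sp2 bond between C1 of ring C and the benzylic CH2 of the B–C bridge is cut. Forward, hydroboration of vinyl arene 9 gives alkylborane 13, which is cross-coupled with aryl bromide 12. This keeps the fluoro aldehyde in a small fragment and avoids carbonyl olefination when a formyl group must survive. Bromide 12 comes from 10 by deprotonation between fluorine and methoxy (aryllithium 11) and formylation, which fixes the substitution pattern without an isomer problem.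

9 to 7 and 8. The ring A oxygen–ring B carbon bond is cut, so that ring B arrives as boronic acid 8 with the vinyl handle in place. A copper-mediated oxidative coupling at room temperature has to arylate the single free phenol of 7.

7 to 6 to 5 to 2 and 3. The central C–C bond of the A–D bridge is cut as a C=C bond, formed by Wittig reaction of aldehyde 2 with the ylide 4 derived from phosphonium salt 3. The ring D phenol of 5 is then capped to give 6. One hydrogenation saturates the alkene and removes the benzyl group, so 7 has exactly one free hydroxyl, on ring A.

2 to 1. The O–benzyl bond is cut; 1 already carries the ring A oxygen pattern with the correct oxygen free.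

## Alternatives that were turned down

Alternative 1: Ring A is taken apart into the diazo ketone A1, which carries rings D, C and a brominated ring B, and the dialkoxyalkyne A2. On irradiation A1 would undergo Wolff rearrangement to a vinylketene, add to A2, and pass through electrocyclic ring opening and six-electron closure to the phenol A3. Three ring C–C bonds form, and the oxygen that must later be arylated emerges as the only free hydroxyl beside two tert-butyl ethers.
- For it: regiocontrol on ring A is complete. The tert-butyl ethers would come off under mild acid, which is gentler than the final Lewis-acid demethylation of the chosen route; on this point it is stronger.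
- Against it: the oxygen pattern of ring A is not a problem here, because 1 is purchasable with that pattern. A1 needs a long linear build-up that already contains the hindered ring C–O–ring D ether, made intermolecularly. A2 is a labile, non-catalogue alkyne. The macrocycle would still have to be closed afterwards by a copper-mediated etherification next to a bulky tert-butoxy group.
- Comparison: the chosen route forms the hardest ether and the ring in one step and buys ring A. The milder final deprotection does not make up for the many extra steps.

Alternative 2: The bond between the para carbon of ring A and the bridge CH2 is cut, leading back to the macrocyclic 2-arylallyl ether A4 of the central ring A oxygen. Heating A4 would cause a [3,3] Claisen shift to an ortho carbon that is blocked (by OMe or OAr), then a Cope shift to the para carbon and rearomatisation to the phenol A5.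
- For it: the step is thermal and reagent-free, and its site selectivity is fixed by the blocked ortho positions. The ring would be closed earlier by simple O-alkylation with an allylic electrophile, which is an easier macrocyclisation than substitution at a hindered aryl fluoride; on this point it is stronger.
- Against it: A5 has one carbon too many. The exocyclic methylene must be cut out by oxidative cleavage and benzylic deoxygenation, which adds steps and exposes electron-rich rings to oxidants. The ortho dienone intermediate, with an oxygen substituent on its quaternary carbon, can rearomatise by losing that substituent. Both sigmatropic transition states must be reached inside a macrocycle at high temperature. The hindered ring C ether is not addressed and must still be made another way.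
- Comparison: the chosen route carries no surplus carbon and puts the one difficult bond into the ring-closing step.

Alternative 3: Both ortho bonds of ring D are cut. A fluoride source would release the aryne from A6; the phenoxide of A7 would add to it, and the ortho aryl anion would be trapped by the aldehyde carbon of glyoxal A8 to give the racemic hydroxy ketone A9.
- For it: three fragments are joined in one metal-free step. The hindered ring C–O bond forms by addition of the phenoxide to an unhindered, very electrophilic aryne, so ring C needs no activating group; for this bond it is at least as good as SNAr.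
- Against it: the aryl anion next to an aryloxy group is quickly protonated by the phenol, so capture by the carbonyl must outrun proton transfer. A8 is consumed reversibly by phenoxide and water and offers a second electrophilic carbon. A9 carries two surplus oxygens on the bridge, whose reductive removal must spare the aryl bromide needed for a later copper-mediated ring closure.
- Comparison: the sequence after the key step is longer (two deoxygenations, debenzylation, macro-etherification, demethylation), and the ring closure remains a separate, hindered coupling. In the chosen route the activating group is itself the future hydroxyl.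

Key step: step 9

Assumption: 19 is achiral and conformationally mobile, so no stereocontrol is planned. Compounds 1, 3, 8 and 10 are taken as purchasable.

## Route

Step 1
Reactants: 1 3-hydroxy-4,5-dimethoxybenzaldehyde
Product: 2 3-(benzyloxy)-4,5-dimethoxybenzaldehyde
Conditions: BnBr, K2CO3, DMF, rt
Reagents that add atoms: benzyl bromide, BrCc1ccccc1
Why: Williamson etherification of the phenoxide with a benzylic bromide. Benzyl is chosen because the hydrogenation of step 4 removes it together with the alkene, so it costs no separate deprotection.

Step 2
Reactants: 2 3-(benzyloxy)-4,5-dimethoxybenzaldehyde; 3 (2-hydroxybenzyl)triphenylphosphonium bromide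
Product: 5 2-[2-[3-(benzyloxy)-4,5-dimethoxyphenyl]ethenyl]phenol (E/Z mixture), via potassium phenoxide ylide 4 (not isolated)
Conditions: 3, KOtBu (2.4 equiv), THF, 0 °C; then 2, 0 °C → rt; 1 M HCl
Reagents that add atoms: potassium tert-butoxide, CC(C)(C)[O-].[K+] (supplies only the potassium counter-ion of 4)
Why: Wittig olefination. Two equivalents of base remove the phenol proton and then the benzylic proton of 3, and the semi-stabilised ylide 4 adds to the aryl aldehyde. The alkene geometry does not matter because the double bond is saturated in step 4.

Step 3
Reactants: 5 2-[2-[3-(benzyloxy)-4,5-dimethoxyphenyl]ethenyl]phenol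
Product: 6 1-(benzyloxy)-2,3-dimethoxy-5-[2-[2-(methoxymethoxy)phenyl]ethenyl]benzene (E/Z mixture)
Conditions: MOMCl, iPr2NEt, DCM, 0 °C → rt
Reagents that add atoms: chloromethyl methyl ether, COCCl
Why: O-alkylation of the phenol to its methoxymethyl acetal. This group survives hydrogenation, the copper and palladium couplings and base, and is later removed by dilute acid without harm to the aldehyde or the aryl fluoride.

Step 4
Reactants: 6 1-(benzyloxy)-2,3-dimethoxy-5-[2-[2-(methoxymethoxy)phenyl]ethenyl]benzene
Product: 7 2,3-dimethoxy-5-[2-[2-(methoxymethoxy)phenyl]ethyl]phenol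
Conditions: H2 (1 atm), 10% Pd/C, EtOAc/EtOH, rt
Reagents that add atoms: none
Why: Catalytic hydrogenation saturates the stilbene double bond (both isomers give the same bibenzyl) and hydrogenolyses the benzyl ether in one operation. The acetal and methyl ethers are inert, so only the ring A hydroxyl is set free.

Step 5
Reactants: 7 2,3-dimethoxy-5-[2-[2-(methoxymethoxy)phenyl]ethyl]phenol; 8 (4-vinylphenyl)boronic acid
Product: 9 1-(4-ethenylphenoxy)-2,3-dimethoxy-5-[2-[2-(methoxymethoxy)phenyl]ethyl]benzene
Conditions: Cu(OAc)2 (1 equiv), pyridine (5 equiv), 4 Å MS, DCM, dry air, rt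
Reagents that add atoms: none
Why: Chan–Lam oxidative O-arylation. The aryl group passes from boron to the divalent copper phenoxide, oxidation gives a trivalent copper aryl phenoxide, and C–O reductive elimination follows; O2 of the air returns the copper to the divalent state, so the copper salt is not consumed. The weakly basic room-temperature conditions leave the vinyl group and the acetal untouched.

Step 6
Reactants: 10 4-bromo-3-fluoroanisole (1-bromo-2-fluoro-4-methoxybenzene)
Product: 12 3-bromo-2-fluoro-6-methoxybenzaldehyde, via aryllithium 11 (not isolated)
Conditions: LiN(iPr)2, THF, −78 °C; then DMF, −78 → 0 °C; 1 M HCl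
Reagents that add atoms: lithium diisopropylamide, CC(C)[N-]C(C)C.[Li+] (lithium of 11); N,N-dimethylformamide, CN(C)C=O (formyl group of 12)
Why: Directed ortho-metalation and formylation. The proton between fluorine and methoxy is the most acidic of 10 and the amide base does not exchange the bromine, so 11 forms at that carbon and is trapped by DMF. The pattern of 12 (CHO between F and OMe, Br next to F) is thus fixed by the starting material.

Step 7
Reactants: 9 1-(4-ethenylphenoxy)-2,3-dimethoxy-5-[2-[2-(methoxymethoxy)phenyl]ethyl]benzene; 12 3-bromo-2-fluoro-6-methoxybenzaldehyde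
Product: 14 3-[2-[4-[2,3-dimethoxy-5-[2-[2-(methoxymethoxy)phenyl]ethyl]phenoxy]phenyl]ethyl]-2-fluoro-6-methoxybenzaldehyde, via alkylborane 13 (not isolated)
Conditions: 9, 9-BBN-H (0.98 equiv), THF, 0 °C → rt; then 12 (1.1 equiv), PdCl2(dppf) (5 mol %), 3 M aq K3PO4, DMF, 50 °C
Reagents that add atoms: 9-borabicyclo[3.3.1]nonane, [H]B1C2CCCC1CCC2 (its boryl group is in 13 only; 14 keeps just its hydrogen)
Why: Anti-Markovnikov hydroboration of the styrene, then B-alkyl Suzuki–Miyaura coupling: oxidative addition of the aryl bromide to zerovalent palladium, base-assisted transfer of the primary alkyl group, and reductive elimination, with the dppf ligand holding back β-hydride elimination. The borane is used in slight deficit so that no B–H is left to reduce the aldehyde. The mild phosphate base at 50 °C should leave the aryl fluoride in place.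

Step 8
Reactants: 14 3-[2-[4-[2,3-dimethoxy-5-[2-[2-(methoxymethoxy)phenyl]ethyl]phenoxy]phenyl]ethyl]-2-fluoro-6-methoxybenzaldehyde
Product: 15 2-fluoro-3-[2-[4-[5-[2-(2-hydroxyphenyl)ethyl]-2,3-dimethoxyphenoxy]phenyl]ethyl]-6-methoxybenzaldehyde
Conditions: 2 M HCl, THF, 45 °C
Reagents that add atoms: none
Why: Acid hydrolysis of the methoxymethyl acetal. The aqueous medium keeps the aldehyde free, and aryl fluoride, methyl ethers and diaryl ether are stable to dilute acid.

Step 9
Reactants: 15 2-fluoro-3-[2-[4-[5-[2-(2-hydroxyphenyl)ethyl]-2,3-dimethoxyphenoxy]phenyl]ethyl]-6-methoxybenzaldehyde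
Product: 16 macrocyclic aldehyde (17-membered ring of 19 with CHO at ring C C3 and OMe at ring C C4 and on both free oxygens of ring A)
Conditions: Cs2CO3 (4 equiv), 4 Å MS, DMF, 100 °C, Ar; 15 added by syringe pump over 12 h to a final 0.002 M
Reagents that add atoms: none
Why: Cs2CO3 deprotonates the ring D phenol, and the caesium phenoxide adds to C2 of ring C, the carbon bearing fluorine, to give a Meisenheimer adduct whose negative charge is spread over C1, C3 and C5 and onto the formyl oxygen at C3; loss of fluoride then restores the arene (addition–elimination, SNAr). The closest known reaction type is the intramolecular SNAr macroetherification of aryl fluorides activated by an ortho nitro or carbonyl group, as used for macrocyclic diaryl ethers. The 17-membered ring closes in the exo-trig mode, because the C2=C3 π bond that accepts the electron pair has C3 outside the new ring. No stereocentre is formed. Ring closure must beat intermolecular etherification, and this is secured by slow addition of 15 to a hot, dilute suspension of the base, which keeps the standing concentration of phenoxide very low. Site selectivity comes from the substrate: C2–F is the only carbon that combines an ortho acceptor with a good SNAr leaving group, the methoxy group at C4 being a far poorer one and the other rings unactivated. Fluorine is small enough to allow attack at a carbon flanked by the chain at C1 and the formyl group at C3, and addition of the phenoxide to the aldehyde is reversible and unproductive. Molecular sieves keep hydroxide away from the activated fluoride.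

Step 10
Reactants: 16 macrocyclic aldehyde
Product: 18 macrocyclic ring C phenol (as 16 but OH in place of CHO at ring C C3), via aryl formate 17 (not isolated)
Conditions: mCPBA (1.5 equiv), DCM, 0 °C → rt; then K2CO3 (cat.), MeOH, rt
Reagents that add atoms: 3-chloroperoxybenzoic acid, OOC(=O)c1cccc(Cl)c1
Why: Baeyer–Villiger variant of the Dakin oxidation. The peracid adds to the aldehyde, and the aryl group, made electron-rich by two ortho oxygen substituents, migrates in preference to hydride to give formate 17, which is methanolysed. No alkene or amine is present to compete for the peracid.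

Step 11
Reactants: 18 macrocyclic ring C phenol
Product: 19 target CNP0114693.0 (macrocyclic tetraphenol)
Conditions: BBr3 (9 equiv), DCM, −78 °C → rt; then H2O, 0 °C, under Ar
Reagents that add atoms: none
Why: Lewis-acid cleavage of the three aryl methyl ethers (coordination of boron to oxygen, then bromide attack on methyl). Diaryl ethers are inert to BBr3, so the macrocycle stays intact, and work-up under argon protects the catechols.

## Compound list

1 | 3-hydroxy-4,5-dimethoxybenzaldehyde | COc1cc(C=O)cc(O)c1OC | starting material
2 | 3-(benzyloxy)-4,5-dimethoxybenzaldehyde | COc1cc(C=O)cc(OCc2ccccc2)c1OC | intermediate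
3 | (2-hydroxybenzyl)triphenylphosphonium bromide | Oc1ccccc1C[P+](c1ccccc1)(c1ccccc1)c1ccccc1.[Br-] | starting material
4 | potassium 2-[(triphenylphosphoranylidene)methyl]phenolate (ylide, not isolated) | [K+].[O-]c1ccccc1C=P(c1ccccc1)(c1ccccc1)c1ccccc1 | intermediate
5 | 2-[2-[3-(benzyloxy)-4,5-dimethoxyphenyl]ethenyl]phenol (E/Z mixture) | COc1cc(C=Cc2ccccc2O)cc(OCc2ccccc2)c1OC | intermediate
6 | 1-(benzyloxy)-2,3-dimethoxy-5-[2-[2-(methoxymethoxy)phenyl]ethenyl]benzene (E/Z mixture) | COCOc1ccccc1C=Cc1cc(OC)c(OC)c(OCc2ccccc2)c1 | intermediate
7 | 2,3-dimethoxy-5-[2-[2-(methoxymethoxy)phenyl]ethyl]phenol | COCOc1ccccc1CCc1cc(O)c(OC)c(OC)c1 | intermediate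
8 | (4-vinylphenyl)boronic acid | C=Cc1ccc(cc1)B(O)O | starting material
9 | 1-(4-ethenylphenoxy)-2,3-dimethoxy-5-[2-[2-(methoxymethoxy)phenyl]ethyl]benzene | COCOc1ccccc1CCc1cc(OC)c(OC)c(Oc2ccc(C=C)cc2)c1 | intermediate
10 | 4-bromo-3-fluoroanisole (1-bromo-2-fluoro-4-methoxybenzene) | COc1ccc(Br)c(F)c1 | starting material
11 | (3-bromo-2-fluoro-6-methoxyphenyl)lithium (not isolated) | [Li]c1c(OC)ccc(Br)c1F | intermediate
12 | 3-bromo-2-fluoro-6-methoxybenzaldehyde | O=Cc1c(OC)ccc(Br)c1F | intermediate
13 | 9-[2-[4-[2,3-dimethoxy-5-[2-[2-(methoxymethoxy)phenyl]ethyl]phenoxy]phenyl]ethyl]-9-borabicyclo[3.3.1]nonane (not isolated) | COCOc1ccccc1CCc1cc(OC)c(OC)c(Oc2ccc(CCB3C4CCCC3CCC4)cc2)c1 | intermediate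
14 | 3-[2-[4-[2,3-dimethoxy-5-[2-[2-(methoxymethoxy)phenyl]ethyl]phenoxy]phenyl]ethyl]-2-fluoro-6-methoxybenzaldehyde | O=Cc1c(OC)ccc(CCc2ccc(Oc3cc(CCc4ccccc4OCOC)cc(OC)c3OC)cc2)c1F | intermediate
15 | 2-fluoro-3-[2-[4-[5-[2-(2-hydroxyphenyl)ethyl]-2,3-dimethoxyphenoxy]phenyl]ethyl]-6-methoxybenzaldehyde | O=Cc1c(OC)ccc(CCc2ccc(Oc3cc(CCc4ccccc4O)cc(OC)c3OC)cc2)c1F | intermediate
16 | macrocyclic aldehyde (ring C: C3 CHO, C4 OMe; ring A: two OMe) | O=Cc1c(OC)ccc2CCc3ccc(cc3)Oc3cc(cc(OC)c3OC)CCc3ccccc3Oc12 | intermediate
17 | macrocyclic aryl formate (ring C: C3 OCHO; not isolated) | O=COc1c(OC)ccc2CCc3ccc(cc3)Oc3cc(cc(OC)c3OC)CCc3ccccc3Oc12 | intermediate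
18 | macrocyclic ring C phenol (ring C: C3 OH, C4 OMe; ring A: two OMe) | Oc1c(OC)ccc2CCc3ccc(cc3)Oc3cc(cc(OC)c3OC)CCc3ccccc3Oc12 | intermediate
19 | CNP0114693.0, macrocyclic bis(bibenzyl) tetraphenol | Oc1cc2cc(c1O)Oc1ccc(cc1)CCc1ccc(O)c(O)c1Oc1ccccc1CC2 | target

## Step count and risk

Total: 11 steps. Longest linear sequence: 10 steps (steps 1–5 and 7–11, from 1 to 19); step 6 is a one-step branch.

Least certain steps:

Step 9 (key step).
- What may go wrong: intermolecular etherification may outrun ring closure and give oligomers. The substitution itself may be slow, because a single formyl group activates the fluoride and its acceptor strength is lowered by the neighbouring methoxy group. Long heating then lets dimethylamine from the solvent, or traces of hydroxide, attack the fluoride.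
- Fallback (from 9 and 12, back at 16): make the hindered ether intermolecularly, where concentration can drive it, and close the ring at the B–C bridge. The acetal of 9 is hydrolysed (dilute HCl, THF, rt) to the vinyl phenol F1. Its phenoxide displaces the fluoride of 12 (K2CO3, DMF, 90 °C, concentrated solution) to give the bromo aldehyde diaryl ether F2. The aldehyde is masked (ethylene glycol, cat. pyridinium tosylate, toluene, water removal) as the dioxolane F3. Hydroboration of the vinyl group with 9-BBN-H gives the alkylborane F4, which is cyclised by an intramolecular B-alkyl Suzuki coupling (PdCl2(dppf), aq K3PO4, THF/DMF, high dilution) to the macrocyclic dioxolane F5. Dilute aqueous acid then gives 16.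

Step 7.
- What may go wrong: the formyl group may be reduced by residual boron hydride; hydroxide may displace the activated fluoride in the aqueous base; or the alkylborane may be lost by protodeboronation or β-hydride elimination before transmetalation.
- Fallback (from 12, with 13 made from 9 as before, back at 15): couple a masked aldehyde. 12 is converted (ethylene glycol, cat. TsOH, toluene, water removal) into the bromo fluoro dioxolane F6, which is neither a hydride acceptor nor an SNAr substrate. Coupling of F6 with 13 under the palladium conditions of step 7 gives the doubly acetal-protected open-chain compound F7. The acid treatment of step 8 removes dioxolane and methoxymethyl group together and gives 15.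

Step 5.
- What may go wrong: O-arylation of the phenol, which is flanked by a methoxy group, may be incomplete while the boronic acid is used up by homocoupling, protodeboronation and oxidation; vinyl arene may be lost by polymerisation.
- Fallback (from 7, back at 9): form the ether by SNAr and install the vinyl group afterwards. 7 and 4-fluorobenzaldehyde (K2CO3, DMF, 120 °C) give the diaryl ether aldehyde F8. Wittig methylenation (methyltriphenylphosphonium bromide, KOtBu, THF, 0 °C) turns its formyl group into the vinyl group of 9.

Step 2.
- What may go wrong: conversion may be low because the phenoxide betaine formed from 3 is poorly soluble and its second deprotonation incomplete. The phenoxide may also expel triphenylphosphine to give an ortho-quinone methide that oligomerises.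
- Fallback (from 2, back at 7): replace the olefination by a cross-coupling. Methylenation of 2 (methyltriphenylphosphonium bromide, KOtBu, THF) gives the benzyloxy styrene F9. Hydroboration with 9-BBN-H gives the alkylborane F10, which is coupled with purchased 1-bromo-2-(methoxymethoxy)benzene (PdCl2(dppf), aq K3PO4, THF, 65 °C) to the doubly protected bibenzyl F11. Hydrogenolysis under the conditions of step 4 gives 7.

Step 10.
- What may go wrong: hydride may migrate instead of the aryl group, giving the benzoic acid, since one of the two ortho donors is only an aryloxy group and the carbonyl is flanked on both sides. The peracid may also oxidise the electron-rich ring A.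
- Fallback (from 16, back at 19): turn the substrate into a classical Dakin substrate. BCl3 (DCM, −78 → 0 °C) removes, through chelation to the carbonyl, only the methyl ether ortho to the formyl group and gives the macrocyclic salicylaldehyde F12. Alkaline H2O2 (NaOH, THF/H2O, 0 °C) then effects the Dakin oxidation, in which the ortho phenoxide ensures aryl migration, to the ring C catechol F13. BBr3 as in step 11 removes the two remaining methyl ethers and gives 19.

## Further compounds

F1 | step 9 | 2-[2-[3-(4-ethenylphenoxy)-4,5-dimethoxyphenyl]ethyl]phenol | C=Cc1ccc(Oc2cc(CCc3ccccc3O)cc(OC)c2OC)cc1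
F2 | step 9 | 3-bromo-2-[2-[2-[3-(4-ethenylphenoxy)-4,5-dimethoxyphenyl]ethyl]phenoxy]-6-methoxybenzaldehyde | O=Cc1c(OC)ccc(Br)c1Oc1ccccc1CCc1cc(OC)c(OC)c(Oc2ccc(C=C)cc2)c1
F3 | step 9 | 2-[3-bromo-2-[2-[2-[3-(4-ethenylphenoxy)-4,5-dimethoxyphenyl]ethyl]phenoxy]-6-methoxyphenyl]-1,3-dioxolane | COc1ccc(Br)c(Oc2ccccc2CCc2cc(OC)c(OC)c(Oc3ccc(C=C)cc3)c2)c1C1OCCO1
F4 | step 9 | 9-BBN adduct of the vinyl group of F3 (B-alkyl-9-borabicyclo[3.3.1]nonane) | COc1ccc(Br)c(Oc2ccccc2CCc2cc(OC)c(OC)c(Oc3ccc(CCB4C5CCCC4CCC5)cc3)c2)c1C1OCCO1
F5 | step 9 | macrocyclic 1,3-dioxolane of 16 | COc1ccc2CCc3ccc(cc3)Oc3cc(cc(OC)c3OC)CCc3ccccc3Oc2c1C1OCCO1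
F6 | step 7 | 2-(3-bromo-2-fluoro-6-methoxyphenyl)-1,3-dioxolane | COc1ccc(Br)c(F)c1C1OCCO1
F7 | step 7 | 2-[3-[2-[4-[2,3-dimethoxy-5-[2-[2-(methoxymethoxy)phenyl]ethyl]phenoxy]phenyl]ethyl]-2-fluoro-6-methoxyphenyl]-1,3-dioxolane | COCOc1ccccc1CCc1cc(OC)c(OC)c(Oc2ccc(CCc3ccc(OC)c(C4OCCO4)c3F)cc2)c1
F8 | step 5 | 4-[2,3-dimethoxy-5-[2-[2-(methoxymethoxy)phenyl]ethyl]phenoxy]benzaldehyde | COCOc1ccccc1CCc1cc(OC)c(OC)c(Oc2ccc(C=O)cc2)c1
F9 | step 2 | 1-(benzyloxy)-5-ethenyl-2,3-dimethoxybenzene | C=Cc1cc(OC)c(OC)c(OCc2ccccc2)c1
F10 | step 2 | 9-[2-[3-(benzyloxy)-4,5-dimethoxyphenyl]ethyl]-9-borabicyclo[3.3.1]nonane | COc1cc(CCB2C3CCCC2CCC3)cc(OCc2ccccc2)c1OC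
F11 | step 2 | 1-(benzyloxy)-2,3-dimethoxy-5-[2-[2-(methoxymethoxy)phenyl]ethyl]benzene | COCOc1ccccc1CCc1cc(OC)c(OC)c(OCc2ccccc2)c1
F12 | step 10 | macrocyclic salicylaldehyde (16 with OH in place of OMe at ring C C4) | O=Cc1c(O)ccc2CCc3ccc(cc3)Oc3cc(cc(OC)c3OC)CCc3ccccc3Oc12
F13 | step 10 | macrocyclic ring C catechol with ring A still dimethylated | Oc1c(O)ccc2CCc3ccc(cc3)Oc3cc(cc(OC)c3OC)CCc3ccccc3Oc12
A1 | alternative 1 | 5-[2-[6-[2-(4-bromophenyl)ethyl]-2,3-dimethoxyphenoxy]phenyl]-1-diazo-3-methylidenepentan-2-one | [N-]=[N+]=CC(=O)C(=C)CCc1ccccc1Oc1c(CCc2ccc(Br)cc2)ccc(OC)c1OC
A2 | alternative 1 | 1,2-di-tert-butoxyethyne | CC(C)(C)OC#COC(C)(C)C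
A3 | alternative 1 | ring A phenol with two tert-butyl ethers (2,3-di-tert-butoxy-5-alkylphenol) | Oc1cc(CCc2ccccc2Oc2c(CCc3ccc(Br)cc3)ccc(OC)c2OC)cc(OC(C)(C)C)c1OC(C)(C)C
A4 | alternative 2 | macrocyclic 2-arylallyl ether of the central ring A oxygen | C=C1COc2c(OC)cccc2Oc2ccc(cc2)CCc2ccc(OC)c(OC)c2Oc2ccccc21
A5 | alternative 2 | macrocyclic phenol with exocyclic methylene on the bridge | C=C1Cc2cc(OC)c(O)c(c2)Oc2ccc(cc2)CCc2ccc(OC)c(OC)c2Oc2ccccc21
A6 | alternative 3 | 2-(trimethylsilyl)phenyl trifluoromethanesulfonate | C[Si](C)(C)c1ccccc1OS(=O)(=O)C(F)(F)F
A7 | alternative 3 | 6-[2-(4-bromophenyl)ethyl]-2,3-dimethoxyphenol | COc1ccc(CCc2ccc(Br)cc2)c(O)c1OC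
A8 | alternative 3 | 2-[3-(benzyloxy)-4,5-dimethoxyphenyl]-2-oxoacetaldehyde | O=CC(=O)c1cc(OC)c(OC)c(OCc2ccccc2)c1
A9 | alternative 3 | ortho-aryloxy benzoin-type adduct (racemic) | COc1ccc(CCc2ccc(Br)cc2)c(Oc2ccccc2C(O)C(=O)c2cc(OC)c(OC)c(OCc3ccccc3)c2)c1OC
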